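## Retrosynthetic overview

1. Target 24 ⇐ C2 ketone 21: the C2 carbonyl is a temporary activating group, removed at the end by reduction and Barton–McCombie deoxygenation.
2. 21 ⇐ acyclic trienone 20 by a macrocyclising type 2 intramolecular Diels–Alder reaction that forms C13–C14 and C1–C15, closing ring A and the twelve-membered ring in one operation and setting C1.
3. Enabling feature: the butenolide ring (O, C18, C12, C11, C10) carries C13 and C15 on adjacent ring carbons, so at the exocyclic-diene oxidation level it locks C13=C12–C11=C15 s-cis; the tetrasubstituted bridgehead alkene C11=C12 of ring A is the cyclohexene double bond a [4+2] addition leaves behind.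
4. 20 ⇐ diene-lactone enal 13 + bifunctional allylstannane 15 (asymmetric allylation, sets C6) + acrolein 18 (Barbier allylation, brings C1, C2, C14).
5. 13 ⇐ alkenyl bromide 8 + stannyl acrylate 10 (Stille coupling and lactonisation); 8 ⇐ bromo-enal 3 + dienolate 6 (asymmetric vinylogous aldol, sets C10). Ring order: lactone (step 6), then ring A and the twelve-membered ring together (step 13).

Key step: step 13

Remark on numbering: atom numbers follow the verticillane skeleton. C1 is the ring-fusion CH; C2 to C10 form the nine-carbon bridge (C20 on C4, acetoxy on C6, C19 on C8, lactone oxygen on C10); C11=C12 is the tetrasubstituted alkene; C13 and C14 are the ring A methylenes; C15 is the gem-dimethyl carbon; C18 is the lactone carbonyl on C12.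

Remark on assumptions: the sense of induction in steps 3 and 9 is taken from the usual models for these catalysts, and the other catalyst enantiomer would be used if the sense proved opposite. The diene-lactones 12, 13, 16, 17, 19 and 20 are assumed to be handled cold, dilute and with BHT.

## Route

Step 1
Reactants: 1 3-methylbut-2-enal
Product: 3 2-bromo-3-methylbut-2-enal, via 2,3-dibromo-3-methylbutanal 2 (not isolated)
Conditions: Br2, CH2Cl2, −78 °C; then Et3N, −78 °C to rt
Reagents that add atoms: bromine, BrBr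
Why: Bromine adds across the enal double bond and triethylamine then removes HBr (acidic α-hydrogen, tertiary β-bromide), the standard addition–elimination route to α-bromo enals.

Step 2
Reactants: 4 ethyl 3-methylbut-2-enoate
Product: 6 tert-butyl[(1-ethoxy-3-methylbuta-1,3-dien-1-yl)oxy]dimethylsilane, via lithium dienolate 5 (not isolated)
Conditions: LiN(iPr)2, THF, −78 °C; then TBSCl, DMPU, −78 °C to rt
Reagents that add atoms: tert-butyldimethylsilyl chloride, CC(C)(C)[Si](C)(C)Cl
Why: Kinetic γ-deprotonation of the ester gives the lithium dienolate, which is trapped on oxygen (O-silylation to the silyl dienol ether); the ketene acetal geometry is inconsequential.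

Step 3
Reactants: 3 2-bromo-3-methylbut-2-enal; 6 tert-butyl[(1-ethoxy-3-methylbuta-1,3-dien-1-yl)oxy]dimethylsilane
Product: 7 ethyl (2E,5R)-6-bromo-5-hydroxy-3,7-dimethylocta-2,6-dienoate
Conditions: SiCl4 (1.1 equiv), chiral bisphosphoramide (R,R)-[CH2]5[N(Me)P(=O)(N,N'-dimethyl-1,1'-binaphthalene-2,2'-diamide)]2 (5 mol%), iPr2NEt (10 mol%), CH2Cl2, −78 °C; aq. NaHCO3
Reagents that add atoms: none
Why: In this Lewis base-catalysed, SiCl4-mediated asymmetric vinylogous Mukaiyama aldol reaction the phosphoramide-bound trichlorosilyl cation activates the conjugated aldehyde and the dienolate should attack through its γ-carbon on the Re face, setting C10 as R and giving the (E)-enoate.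

Step 4
Reactants: 7 ethyl (2E,5R)-6-bromo-5-hydroxy-3,7-dimethylocta-2,6-dienoate
Product: 8 (2E,5R)-6-bromo-3,7-dimethylocta-2,6-diene-1,5-diol
Conditions: iBu2AlH (3.5 equiv), CH2Cl2, −78 to 0 °C; aq. potassium sodium tartrate
Reagents that add atoms: none
Why: iBu2AlH reduces the conjugated ester by 1,2-addition to the allylic alcohol (ester reduction) without touching the alkenyl bromide, the alkene geometry or C10.

Step 5
Reactants: 9 methyl prop-2-ynoate
Product: 10 methyl 2-(tributylstannyl)prop-2-enoate
Conditions: Bu3SnH, Pd(PPh3)4 (2 mol%), THF, 0 °C to rt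
Reagents that add atoms: tributyltin hydride, CCCC[SnH](CCCC)CCCC
Why: Palladium-catalysed syn-hydrostannation of an alkynoate places tin on the α-carbon regioselectively.

Step 6
Reactants: 8 (2E,5R)-6-bromo-3,7-dimethylocta-2,6-diene-1,5-diol; 10 methyl 2-(tributylstannyl)prop-2-enoate
Product: 12 (5R)-5-[(2E)-4-hydroxy-2-methylbut-2-en-1-yl]-3-methylidene-4-(propan-2-ylidene)oxolan-2-one, via hydroxy ester 11 (not isolated)
Conditions: Pd(PPh3)4 (10 mol%), CuI (20 mol%), CsF (2 equiv), DMF, 45 °C; then PPTS (cat.), CH2Cl2, rt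
Reagents that add atoms: none
Why: A Stille coupling with copper and fluoride activation (suited to hindered alkenyl partners) joins C11 to C12, and the γ-hydroxy acrylate so formed closes to the five-membered lactone by transesterification, leaving C10 untouched.

Step 7
Reactants: 12 (5R)-5-[(2E)-4-hydroxy-2-methylbut-2-en-1-yl]-3-methylidene-4-(propan-2-ylidene)oxolan-2-one
Product: 13 (2E)-3-methyl-4-[(2R)-4-methylidene-5-oxo-3-(propan-2-ylidene)oxolan-2-yl]but-2-enal
Conditions: Dess–Martin periodinane, CH2Cl2, 0 °C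
Reagents that add atoms: none
Why: Dess–Martin oxidation converts the primary allylic alcohol into the enal under neutral conditions that leave the diene-lactone and the (E)-alkene intact.

Step 8
Reactants: 14 3-chloro-2-(chloromethyl)prop-1-ene
Product: 15 tributyl[2-(chloromethyl)prop-2-en-1-yl]stannane
Conditions: Bu3SnH, LiN(iPr)2, THF, −78 °C; then 14 (excess), −78 °C
Reagents that add atoms: tributyltin hydride, CCCC[SnH](CCCC)CCCC
Why: SN2 displacement of one allylic chloride of the excess dichloride by tributylstannyllithium gives the bifunctional allylstannane.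

Step 9
Reactants: 13 (2E)-3-methyl-4-[(2R)-4-methylidene-5-oxo-3-(propan-2-ylidene)oxolan-2-yl]but-2-enal; 15 tributyl[2-(chloromethyl)prop-2-en-1-yl]stannane
Product: 16 (5R)-5-[(2E,4S)-6-(chloromethyl)-4-hydroxy-2-methylhepta-2,6-dien-1-yl]-3-methylidene-4-(propan-2-ylidene)oxolan-2-one
Conditions: (S)-BINOL (20 mol%), Ti(OiPr)4 (10 mol%), 4 Å MS, CH2Cl2, −20 °C; aq. NaHCO3
Reagents that add atoms: none
Why: In this Keck asymmetric allylation the (S)-BINOL/Ti(OiPr)4 complex activates the enal and the allylstannane should add 1,2 on the Si face, setting C6 as S; the allylic chloride and the diene-lactone are inert, and the 2-substituted allyl unit has equivalent termini.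

Step 10
Reactants: 16 (5R)-5-[(2E,4S)-6-(chloromethyl)-4-hydroxy-2-methylhepta-2,6-dien-1-yl]-3-methylidene-4-(propan-2-ylidene)oxolan-2-one
Product: 17 (2E,4S)-6-(chloromethyl)-2-methyl-1-[(2R)-4-methylidene-5-oxo-3-(propan-2-ylidene)oxolan-2-yl]hepta-2,6-dien-4-yl acetate
Conditions: Ac2O, pyridine, DMAP (cat.), CH2Cl2, 0 °C
Reagents that add atoms: acetic anhydride, CC(=O)OC(C)=O
Why: DMAP-catalysed acylation of the secondary allylic alcohol proceeds with retention at C6.

Step 11
Reactants: 17 (2E,4S)-6-(chloromethyl)-2-methyl-1-[(2R)-4-methylidene-5-oxo-3-(propan-2-ylidene)oxolan-2-yl]hepta-2,6-dien-4-yl acetate; 18 prop-2-enal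
Product: 19 (2E,4S)-8-hydroxy-2-methyl-6-methylidene-1-[(2R)-4-methylidene-5-oxo-3-(propan-2-ylidene)oxolan-2-yl]deca-2,9-dien-4-yl acetate (C2 epimers in skeleton numbering)
Conditions: indium powder, NaI (cat.), DMF/H2O, rt
Reagents that add atoms: none
Why: The indium-mediated Barbier allylation tolerates esters, lactones and water and adds the allyl unit 1,2 to acrolein, creating C2–C3; the C2 carbinol configuration is irrelevant because it is oxidised next.

Step 12
Reactants: 19 (2E,4S)-8-hydroxy-2-methyl-6-methylidene-1-[(2R)-4-methylidene-5-oxo-3-(propan-2-ylidene)oxolan-2-yl]deca-2,9-dien-4-yl acetate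
Product: 20 (2E,4S)-2-methyl-6-methylidene-1-[(2R)-4-methylidene-5-oxo-3-(propan-2-ylidene)oxolan-2-yl]-8-oxodeca-2,9-dien-4-yl acetate
Conditions: Dess–Martin periodinane, NaHCO3, CH2Cl2, 0 °C; crude used at once
Reagents that add atoms: none
Why: Buffered Dess–Martin oxidation of the allylic carbinol gives the vinyl ketone without acid or base strong enough to move C4=C20 into conjugation.

Step 13
Reactants: 20 (2E,4S)-2-methyl-6-methylidene-1-[(2R)-4-methylidene-5-oxo-3-(propan-2-ylidene)oxolan-2-yl]-8-oxodeca-2,9-dien-4-yl acetate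
Product: 21 (1R,6S,7E,10R)-6-acetoxy-2-oxoverticilla-4(20),7,11-trien-18,10-olide
Conditions: PhMe (0.5 mM), BHT (cat.), 110 °C
Reagents that add atoms: none
Why: A concerted thermal [4+2] cycloaddition (type 2 intramolecular Diels–Alder reaction) joins the vinyl ketone C1=C14 to the s-cis-locked exocyclic diene C13=C12–C11=C15, forming C13–C14 and C1–C15 and leaving the double bond at C11=C12; the closest known reactions are type 2 intramolecular Diels–Alder cyclisations of vinyl ketones tethered to the internal carbon of isopropylidene dienes, which give the bridgehead-alkene bicyclo[n.3.1] ring A systems of taxanes, and macrocyclising Diels–Alder closures of activated dienophiles at high dilution. Ring A closes as the cyclohexene of the cycloaddition, and the twelve-membered ring closes at the same time as the 1,3-bridge (meta mode) because the tether leaves the diene at its internal carbon C11. The new stereocentre C1 is controlled by C10: the tether starts at C9 on one face of the lactone, so the dienophile should be delivered to that face with the acyl carbon C2 endo, which puts C2 and C9 on the same side of ring A as the (1R,10R) target requires. The step needs regioselectivity (C14 to C13, C1 to C15), which the polarisation of both partners (largest diene HOMO coefficient at C13, enone β-carbon C14) and the strain of the 1,4-bridged alternative should secure, and it needs cyclisation to outrun dimerisation, which the dilution and the hindered isopropylidene terminus should secure. No Lewis acid is used because a complexed enone would invite cation–olefin attack by the C4=C20 alkene and ionisation of the allylic acetate.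

Step 14
Reactants: 21 (1R,6S,7E,10R)-6-acetoxy-2-oxoverticilla-4(20),7,11-trien-18,10-olide
Product: 22 (1R,6S,7E,10R)-6-acetoxy-2-hydroxyverticilla-4(20),7,11-trien-18,10-olide (C2 epimers)
Conditions: NaBH4, MeOH/THF, −20 °C
Reagents that add atoms: none
Why: Borohydride 1,2-reduction of the isolated ketone should be faster than attack on the tetrasubstituted butenolide or the acetate, and both C2 epimers serve the next step.

Step 15
Reactants: 22 (1R,6S,7E,10R)-6-acetoxy-2-hydroxyverticilla-4(20),7,11-trien-18,10-olide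
Product: 23 (1R,6S,7E,10R)-6-acetoxy-2-[(1H-imidazol-1-ylcarbothioyl)oxy]verticilla-4(20),7,11-trien-18,10-olide
Conditions: 1,1'-thiocarbonyldiimidazole, DMAP (cat.), PhMe, 80 °C
Reagents that add atoms: 1,1'-thiocarbonyldiimidazole, S=C(n1ccnc1)n1ccnc1
Why: Thioacylation of the secondary alcohol under neutral conditions gives the Barton–McCombie substrate without enolisation at C10 or acetate migration.

Step 16
Reactants: 23 (1R,6S,7E,10R)-6-acetoxy-2-[(1H-imidazol-1-ylcarbothioyl)oxy]verticilla-4(20),7,11-trien-18,10-olide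
Product: 24 (1R,6S,7E,10R)-6-acetoxyverticilla-4(20),7,11-trien-18,10-olide (CNP0289913.1)
Conditions: Bu3SnH, AIBN (cat.), PhMe, 90 °C
Reagents that add atoms: none
Why: In the Barton–McCombie deoxygenation the stannyl radical adds to C=S, the C2–O bond fragments, and the secondary C2 radical should take hydrogen from Bu3SnH faster than it can add to a ring alkene, leaving C1, C6 and C10 untouched.

## Compound list

1 | 3-methylbut-2-enal | CC(C)=CC=O | starting material
2 | 2,3-dibromo-3-methylbutanal (racemic, not isolated) | CC(C)(Br)C(Br)C=O | intermediate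
3 | 2-bromo-3-methylbut-2-enal | CC(C)=C(Br)C=O | intermediate
4 | ethyl 3-methylbut-2-enoate | CCOC(=O)C=C(C)C | starting material
5 | lithium 1-ethoxy-3-methylbuta-1,3-dien-1-olate (not isolated) | [Li]OC(OCC)=CC(C)=C | intermediate
6 | tert-butyl[(1-ethoxy-3-methylbuta-1,3-dien-1-yl)oxy]dimethylsilane | CCOC(=CC(C)=C)O[Si](C)(C)C(C)(C)C | intermediate
7 | ethyl (2E,5R)-6-bromo-5-hydroxy-3,7-dimethylocta-2,6-dienoate | CCOC(=O)/C=C(\C)C[C@@H](O)C(Br)=C(C)C | intermediate
8 | (2E,5R)-6-bromo-3,7-dimethylocta-2,6-diene-1,5-diol | OC/C=C(\C)C[C@@H](O)C(Br)=C(C)C | intermediate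
9 | methyl prop-2-ynoate | C#CC(=O)OC | starting material
10 | methyl 2-(tributylstannyl)prop-2-enoate | C=C(C(=O)OC)[Sn](CCCC)(CCCC)CCCC | intermediate
11 | methyl 3-[(1R,3E)-1,5-dihydroxy-3-methylpent-3-en-1-yl]-4-methyl-2-methylidenepent-3-enoate (not isolated) | OC/C=C(\C)C[C@@H](O)C(=C(C)C)C(=C)C(=O)OC | intermediate
12 | (5R)-5-[(2E)-4-hydroxy-2-methylbut-2-en-1-yl]-3-methylidene-4-(propan-2-ylidene)oxolan-2-one | OC/C=C(\C)C[C@H]1OC(=O)C(=C)C1=C(C)C | intermediate
13 | (2E)-3-methyl-4-[(2R)-4-methylidene-5-oxo-3-(propan-2-ylidene)oxolan-2-yl]but-2-enal | O=C/C=C(\C)C[C@H]1OC(=O)C(=C)C1=C(C)C | intermediate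
14 | 3-chloro-2-(chloromethyl)prop-1-ene | C=C(CCl)CCl | starting material
15 | tributyl[2-(chloromethyl)prop-2-en-1-yl]stannane | C=C(CCl)C[Sn](CCCC)(CCCC)CCCC | intermediate
16 | (5R)-5-[(2E,4S)-6-(chloromethyl)-4-hydroxy-2-methylhepta-2,6-dien-1-yl]-3-methylidene-4-(propan-2-ylidene)oxolan-2-one | C=C(CCl)C[C@H](O)/C=C(\C)C[C@H]1OC(=O)C(=C)C1=C(C)C | intermediate
17 | (2E,4S)-6-(chloromethyl)-2-methyl-1-[(2R)-4-methylidene-5-oxo-3-(propan-2-ylidene)oxolan-2-yl]hepta-2,6-dien-4-yl acetate | C=C(CCl)C[C@H](OC(C)=O)/C=C(\C)C[C@H]1OC(=O)C(=C)C1=C(C)C | intermediate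
18 | prop-2-enal (acrolein) | C=CC=O | starting material
19 | (2E,4S)-8-hydroxy-2-methyl-6-methylidene-1-[(2R)-4-methylidene-5-oxo-3-(propan-2-ylidene)oxolan-2-yl]deca-2,9-dien-4-yl acetate (epimers at the carbinol) | C=CC(O)CC(=C)C[C@H](OC(C)=O)/C=C(\C)C[C@H]1OC(=O)C(=C)C1=C(C)C | intermediate
20 | (2E,4S)-2-methyl-6-methylidene-1-[(2R)-4-methylidene-5-oxo-3-(propan-2-ylidene)oxolan-2-yl]-8-oxodeca-2,9-dien-4-yl acetate | C=CC(=O)CC(=C)C[C@H](OC(C)=O)/C=C(\C)C[C@H]1OC(=O)C(=C)C1=C(C)C | intermediate
21 | (1R,6S,7E,10R)-6-acetoxy-2-oxoverticilla-4(20),7,11-trien-18,10-olide | C=C1CC(=O)[C@@H]2CCC3=C([C@@H](C/C(C)=C/[C@@H](OC(C)=O)C1)OC3=O)C2(C)C | intermediate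
22 | (1R,6S,7E,10R)-6-acetoxy-2-hydroxyverticilla-4(20),7,11-trien-18,10-olide (C2 epimers) | C=C1CC(O)[C@@H]2CCC3=C([C@@H](C/C(C)=C/[C@@H](OC(C)=O)C1)OC3=O)C2(C)C | intermediate
23 | (1R,6S,7E,10R)-6-acetoxy-2-[(1H-imidazol-1-ylcarbothioyl)oxy]verticilla-4(20),7,11-trien-18,10-olide | C=C1CC(OC(=S)n4ccnc4)[C@@H]2CCC3=C([C@@H](C/C(C)=C/[C@@H](OC(C)=O)C1)OC3=O)C2(C)C | intermediate
24 | (1R,6S,7E,10R)-6-acetoxyverticilla-4(20),7,11-trien-18,10-olide (CNP0289913.1) | C=C1CC[C@@H]2CCC3=C([C@@H](C/C(C)=C/[C@@H](OC(C)=O)C1)OC3=O)C2(C)C | target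

## Step count and risks

Total steps: 16. Longest linear sequence: 13 steps (steps 1, 3, 4, 6, 7 and 9 to 16, from 3-methylbut-2-enal).

Most likely to fail:

1. Step 13. The cycloaddition may be too slow at a concentration low enough to suppress dimerisation through the α-methylene lactone, endo/exo control at C1 may be poor, and C4=C20 may drift into conjugation with the C2 ketone on prolonged heating. The fallback sets out from 17 and returns at 22. 17 and acrolein 18 (excess, PhMe, BHT, 60 °C) should undergo the intermolecular Diels–Alder reaction, forming the same C13–C14 and C1–C15 bonds, to give the ring A aldehyde (2E,4S)-6-(chloromethyl)-1-[(1R,6R)-6-formyl-7,7-dimethyl-3-oxo-1,3,4,5,6,7-hexahydro-2-benzofuran-1-yl]-2-methylhepta-2,6-dien-4-yl acetate F1. Its C1 epimer can be equilibrated with DBU through the formyl α-position. CrCl2 (NaI cat., THF, high dilution) should then effect an intramolecular Nozaki–Hiyama allylation of the formyl group by the allylic chloride, closing C2–C3 and the twelve-membered ring to give 22.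

2. Step 6. Oxidative addition and transmetalation at the tetrasubstituted alkenyl bromide may be slower than protodestannylation or homocoupling of 10. The fallback sets out from 8 and returns at 12, reversing the polarity of the coupling. TESCl/imidazole should give the bis(triethylsilyl) ether (2E,5R)-6-bromo-3,7-dimethyl-1,5-bis(triethylsilyloxy)octa-2,6-diene F2. tBuLi (THF, −78 °C) should give the alkenyllithium [(2E,5R)-3,7-dimethyl-1,5-bis(triethylsilyloxy)octa-2,6-dien-6-yl]lithium F3, and ZnBr2 the alkenylzinc bromide [(2E,5R)-3,7-dimethyl-1,5-bis(triethylsilyloxy)octa-2,6-dien-6-yl]zinc bromide F4. Negishi coupling with methyl 2-bromoprop-2-enoate (Pd(PPh3)4, THF, rt) should give the diene ester methyl 4-methyl-3-[(1R,3E)-3-methyl-1,5-bis(triethylsilyloxy)pent-3-en-1-yl]-2-methylidenepent-3-enoate F5. HF·pyridine should then remove both silyl groups and trigger lactonisation to 12.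

3. Step 9. Addition to the β,β-disubstituted enal may be sluggish, giving the diene-lactone time to dimerise, and enantioselectivity may erode. The fallback sets out from 13 and returns at 16, moving stereocontrol from C–C bond formation to a ketone reduction. Indium-mediated Barbier allylation of 13 with 14 (indium powder, NaI cat., DMF/H2O) should give the C6-epimeric alcohols (5R)-5-[(2E,4RS)-6-(chloromethyl)-4-hydroxy-2-methylhepta-2,6-dien-1-yl]-3-methylidene-4-(propan-2-ylidene)oxolan-2-one F6. Dess–Martin oxidation should give the enone (5R)-5-[(2E)-6-(chloromethyl)-2-methyl-4-oxohepta-2,6-dien-1-yl]-3-methylidene-4-(propan-2-ylidene)oxolan-2-one F7. Corey–Bakshi–Shibata reduction with the (R)-2-methyl-oxazaborolidine and catecholborane (PhMe, −78 °C) should then deliver 16.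

Further compounds
F1 | step 13 | (2E,4S)-6-(chloromethyl)-1-[(1R,6R)-6-formyl-7,7-dimethyl-3-oxo-1,3,4,5,6,7-hexahydro-2-benzofuran-1-yl]-2-methylhepta-2,6-dien-4-yl acetate | O=C[C@@H]1CCC2=C([C@@H](C/C(C)=C/[C@@H](OC(C)=O)CC(=C)CCl)OC2=O)C1(C)C
F2 | step 6 | (2E,5R)-6-bromo-3,7-dimethyl-1,5-bis(triethylsilyloxy)octa-2,6-diene | CC[Si](CC)(CC)OC/C=C(\C)C[C@@H](O[Si](CC)(CC)CC)C(Br)=C(C)C
F3 | step 6 | [(2E,5R)-3,7-dimethyl-1,5-bis(triethylsilyloxy)octa-2,6-dien-6-yl]lithium | CC[Si](CC)(CC)OC/C=C(\C)C[C@@H](O[Si](CC)(CC)CC)C([Li])=C(C)C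
F4 | step 6 | [(2E,5R)-3,7-dimethyl-1,5-bis(triethylsilyloxy)octa-2,6-dien-6-yl]zinc bromide | CC[Si](CC)(CC)OC/C=C(\C)C[C@@H](O[Si](CC)(CC)CC)C([Zn]Br)=C(C)C
F5 | step 6 | methyl 4-methyl-3-[(1R,3E)-3-methyl-1,5-bis(triethylsilyloxy)pent-3-en-1-yl]-2-methylidenepent-3-enoate | CC[Si](CC)(CC)OC/C=C(\C)C[C@@H](O[Si](CC)(CC)CC)C(=C(C)C)C(=C)C(=O)OC
F6 | step 9 | (5R)-5-[(2E,4RS)-6-(chloromethyl)-4-hydroxy-2-methylhepta-2,6-dien-1-yl]-3-methylidene-4-(propan-2-ylidene)oxolan-2-one | C=C(CCl)CC(O)/C=C(\C)C[C@H]1OC(=O)C(=C)C1=C(C)C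
F7 | step 9 | (5R)-5-[(2E)-6-(chloromethyl)-2-methyl-4-oxohepta-2,6-dien-1-yl]-3-methylidene-4-(propan-2-ylidene)oxolan-2-one | C=C(CCl)CC(=O)/C=C(\C)C[C@H]1OC(=O)C(=C)C1=C(C)C
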